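In bisabolane numbering (ring C1–C6; C6 carries C7=C14H2; methyl C15 on C3) the cyclohexane ring hides a 1,5-diene: ring CH2 C1 and ring methine C6 are the central atoms of C3=C2–C1–C6–C7=C14, the C2/C3 oxirane being a masked ring olefin. Everything rests on a biomimetic allyl cation–allylsilane closure of the C1–C6 bond. An acyclic chain built on L-tartrate (C3–C6, with the C4/C5 diol as trans-dioxolane), bearing a tertiary vinyl carbinol at C3 and a (Z)-allylsilane across C6=C7, ionises and cyclises: one operation forms the carbocycle, sets C6 and delivers both the C2=C3 and the exocyclic C7=C14 olefins. Directed and catalyst-controlled epoxidations finish.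

Key step: step 10

Numbering used throughout: ring C1 (CH2), C2/C3 (oxirane, methyl C15 on C3), C4 and C5 (ring esters), C6 (ring CH); C7 (=C14H2), C8 (side-chain ester), C9, C10/C11 (side-chain oxirane, methyls C12/C13).

Assumption: 7 is drawn as the (R)-carbinol expected from chelation control; any C3 epimer is carried along, because this centre becomes sp2 in step 10.

Step 1
Reactants: 1 dimethyl (4R,5R)-2,2-dimethyl-1,3-dioxolane-4,5-dicarboxylate (dimethyl 2,3-O-isopropylidene-L-tartrate); 2 N,O-dimethylhydroxylamine hydrochloride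
Product: 3 (4R,5R)-N4,N5-dimethoxy-N4,N5,2,2-tetramethyl-1,3-dioxolane-4,5-dicarboxamide
Conditions: MeNH(OMe)·HCl, i-PrMgCl, THF, −20 → 0 °C
Reagents that add atoms: N,O-dimethylhydroxylamine hydrochloride 2, CNOC.Cl
Why: Magnesium-amide aminolysis of both esters (Weinreb amide formation) should proceed without touching the acetal-protected stereocentres C4 and C5.

Step 2
Reactants: 3 bis-Weinreb amide; 4 methylmagnesium bromide
Product: 5 (4R,5R)-5-acetyl-N-methoxy-N,2,2-trimethyl-1,3-dioxolane-4-carboxamide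
Conditions: MeMgBr (1.3 equiv), THF, −15 °C; aq. NH4Cl
Reagents that add atoms: methylmagnesium bromide 4, C[Mg]Br
Why: Weinreb ketone synthesis that should stop at mono-addition, because the magnesium-chelated tetrahedral intermediate at one amide deactivates the twofold-symmetric bis-amide toward a second addition; this installs C3 with its methyl C15.

Step 3
Reactants: 5 keto amide; 6 vinylmagnesium bromide
Product: 7 (4R,5R)-5-[(2R)-2-hydroxybut-3-en-2-yl]-N-methoxy-N,2,2-trimethyl-1,3-dioxolane-4-carboxamide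
Conditions: CH2=CHMgBr (1.2 equiv), THF, −78 °C; aq. NH4Cl
Reagents that add atoms: vinylmagnesium bromide 6, C=C[Mg]Br
Why: Chemoselective Grignard 1,2-addition to the ketone (far more electrophilic than the Weinreb amide at −78 °C) installs C1=C2 as a tertiary vinyl carbinol, the (R) epimer being the one expected from the Cram-chelate model with O4; the trans-dioxolane prevents lactonisation onto the amide.

Step 4
Reactants: 7 tertiary carbinol amide; 8 dimethyl (1-diazo-2-oxopropyl)phosphonate (Ohira–Bestmann reagent)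
Product: 10 (2R)-2-[(4R,5S)-5-ethynyl-2,2-dimethyl-1,3-dioxolan-4-yl]but-3-en-2-ol, via aldehyde 9 (not isolated)
Conditions: i-Bu2AlH (2.5 equiv), CH2Cl2, −78 °C; then MeOH, K2CO3, MeC(O)C(N2)P(O)(OMe)2, 0 °C → rt
Reagents that add atoms: Ohira–Bestmann reagent 8, CC(=O)C(=[N+]=[N-])P(=O)(OC)OC
Why: Weinreb amide reduction should stop at aldehyde 9 (chelated aluminium hemiaminal), and Seyferth–Gilbert homologation in the same flask adds C7 as a terminal alkyne; C5 is not at risk because the trans-dioxolane is the stable epimer.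

Step 5
Reactants: 11 4-methylpent-3-enoic acid; 2 N,O-dimethylhydroxylamine hydrochloride
Product: 12 N-methoxy-N,4-dimethylpent-3-enamide
Conditions: EDC·HCl, N-methylmorpholine, CH2Cl2, 0 °C → rt
Reagents that add atoms: N,O-dimethylhydroxylamine hydrochloride 2, CNOC.Cl
Why: Carbodiimide amide coupling should give the Weinreb amide carrying C8–C13 under conditions that do not move the β,γ-double bond.

Step 6
Reactants: 10 alkyne; 12 Weinreb amide
Product: 13 1-[(4S,5R)-5-[(2R)-2-hydroxybut-3-en-2-yl]-2,2-dimethyl-1,3-dioxolan-4-yl]-6-methylhept-5-en-1-yn-3-one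
Conditions: n-BuLi (2.1 equiv), THF, −78 °C; then 12, −78 → −20 °C; cold aq. NH4Cl
Reagents that add atoms: Weinreb amide 12, CON(C)C(=O)CC=C(C)C
Why: Weinreb ketone synthesis with the lithium acetylide of 10 (alkoxide/acetylide dianion) forms the C7–C8 bond, the chelated tetrahedral intermediate shielding the β,γ-unsaturated ynone from base until the cold quench.

Step 7
Reactants: 13 ynone
Product: 14 (3S)-1-[(4S,5R)-5-[(2R)-2-hydroxybut-3-en-2-yl]-2,2-dimethyl-1,3-dioxolan-4-yl]-6-methylhept-5-en-1-yn-3-ol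
Conditions: RuCl[(S,S)-TsDPEN](p-cymene) (2 mol %), i-PrOH, rt
Reagents that add atoms: none
Why: Noyori asymmetric transfer hydrogenation of an alkynyl ketone, in which the (S,S)-catalyst differentiates alkynyl from alkyl and should set C8 as (S) under base-free conditions that spare the acidic C9 methylene.

Step 8
Reactants: 14 propargylic alcohol; 15 (trimethylsilyl)methylmagnesium chloride
Product: 16 (1Z,3S)-1-[(4S,5R)-5-[(2R)-2-hydroxybut-3-en-2-yl]-2,2-dimethyl-1,3-dioxolan-4-yl]-6-methyl-2-[(trimethylsilyl)methyl]hepta-1,5-dien-3-ol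
Conditions: Me3SiCH2MgCl (5 equiv), CuI (10 mol %), THF, 0 → 40 °C; aq. NH4Cl
Reagents that add atoms: (trimethylsilyl)methylmagnesium chloride 15, C[Si](C)(C)C[Mg]Cl
Why: Hydroxyl-directed, copper-catalysed anti-carbomagnesiation of a propargylic alcohol, in which the C8 magnesium alkoxide should deliver Me3SiCH2 to the proximal C7 and magnesium to C6 within a five-membered chelate, so that protonation on work-up gives the (Z)-allylsilane with CH2SiMe3 cis to C5.

Step 9
Reactants: 16 allylsilane diol; 17 angelic acid [(2Z)-2-methylbut-2-enoic acid]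
Product: 18 (1Z,3S)-1-[(4S,5R)-5-[(2R)-2-hydroxybut-3-en-2-yl]-2,2-dimethyl-1,3-dioxolan-4-yl]-6-methyl-2-[(trimethylsilyl)methyl]hepta-1,5-dien-3-yl (2Z)-2-methylbut-2-enoate
Conditions: angelic acid, 2,4,6-Cl3C6H2COCl, Et3N, toluene, rt; then 16, 80 °C
Reagents that add atoms: angelic acid 17, C/C=C(/C)C(=O)O
Why: Yamaguchi-type esterification via the mixed anhydride should acylate only the secondary allylic C8 hydroxyl (the tertiary C3 carbinol is inert) and, being free of nucleophilic amine catalysts, keep the angelate (Z)-configured.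

Step 10
Reactants: 18 cyclisation precursor
Product: 19 (3S)-6-methyl-2-[(3aS,4S,7aS)-2,2,7-trimethyl-3a,4,5,7a-tetrahydro-1,3-benzodioxol-4-yl]hepta-1,5-dien-3-yl (2Z)-2-methylbut-2-enoate
Conditions: Ca(NTf2)2 (5 mol %), Bu4NPF6 (5 mol %), CH2Cl2, 0 °C → rt
Reagents that add atoms: none
Why: The Lewis acid ionises the tertiary allylic alcohol to the C1–C2–C3 allyl cation, C6 of the allylsilane captures its C1 terminus (SE2′), and loss of silicon from the β-silyl cation at C7 releases the exocyclic C7=C14 methylene; this is an intramolecular Hosomi–Sakurai-type allylation of an allylic cation, the laboratory counterpart of the farnesyl-to-bisabolyl closure. The six-membered ring closes exo with respect to the attacking C6=C7 olefin and endo with respect to the allyl cation (C1, C2 and C3 all end up in the ring), through a chair-like transition state. The new C6 stereocentre is controlled by C5: allylic 1,3-strain with the cis CH2SiMe3 group keeps H5 in the olefin plane, so C1 (tethered through C4) adds to the C6 face that places C7 equatorial and trans to O5, while the trans-dioxolane holds O4 and O5 equatorial. Regioselectivity (C1 versus C3 attack) is secured by ring size (six versus four) and the position of the new exocyclic double bond by the silicon. The C3 carbinol configuration is erased, so both epimers converge, and ionisation of the tertiary carbinol in preference to the secondary allylic angelate rests on cation stability.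

Step 11
Reactants: 19 cyclised acetonide
Product: 20 (3S)-2-[(1S,5S,6S)-5,6-dihydroxy-4-methylcyclohex-3-en-1-yl]-6-methylhepta-1,5-dien-3-yl (2Z)-2-methylbut-2-enoate
Conditions: AcOH/H2O (4:1), 40 °C
Reagents that add atoms: none
Why: Acid hydrolysis of the strained trans-fused isopropylidene acetal should free the C4/C5 diol while the olefins and the allylic angelate are untouched.

Step 12
Reactants: 20 cyclohexenediol; 21 tert-butyl hydroperoxide
Product: 22 (3S)-2-[(1S,3S,4S,5R,6R)-4,5-dihydroxy-6-methyl-7-oxabicyclo[4.1.0]heptan-3-yl]-6-methylhepta-1,5-dien-3-yl (2Z)-2-methylbut-2-enoate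
Conditions: VO(acac)2 (5 mol %), t-BuOOH (1.2 equiv), CH2Cl2, 0 °C → rt
Reagents that add atoms: tert-butyl hydroperoxide 21, CC(C)(C)OO
Why: Vanadium-catalysed hydroxyl-directed epoxidation of the cyclic allylic alcohol should deliver oxygen to C2=C3 on the face of the C4 hydroxyl, setting C2 and C3 cis to O4; the other olefins lack an allylic hydroxyl (C8 is esterified) and should not react.

Step 13
Reactants: 22 epoxy diol; 17 angelic acid
Product: 23 (3S)-6-methyl-2-[(1S,3S,4S,5R,6S)-6-methyl-4,5-bis{[(2Z)-2-methylbut-2-enoyl]oxy}-7-oxabicyclo[4.1.0]heptan-3-yl]hepta-1,5-dien-3-yl (2Z)-2-methylbut-2-enoate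
Conditions: angelic acid (6 equiv), 2,4,6-Cl3C6H2COCl, Et3N, toluene, rt; then 22, 80 °C
Reagents that add atoms: angelic acid 17, C/C=C(/C)C(=O)O
Why: A second Yamaguchi-type angeloylation should esterify both ring hydroxyls, the amine-catalyst-free conditions avoiding isomerisation to tiglate and leaving the oxirane intact.

Step 14
Reactants: 23 tris-angelate; 24 Oxone (2KHSO5·KHSO4·K2SO4, active component KHSO5)
Product: 25 (2S)-1-[(2R)-3,3-dimethyloxiran-2-yl]-3-[(1S,3S,4S,5R,6S)-6-methyl-4,5-bis{[(2Z)-2-methylbut-2-enoyl]oxy}-7-oxabicyclo[4.1.0]heptan-3-yl]but-3-en-2-yl (2Z)-2-methylbut-2-enoate (CNP0258231.3)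
Conditions: D-fructose-derived Shi ketone (30 mol %), Oxone, K2CO3, Bu4NHSO4 (cat.), MeCN/CH2(OMe)2/aq. Na2B4O7 buffer (pH 10.5), 0 °C
Reagents that add atoms: Oxone 24 (KHSO5), [K+].[O-]S(=O)(=O)OO
Why: Shi asymmetric epoxidation, in which the chiral dioxirane should attack only the electron-rich trisubstituted C10=C11 olefin (the enoate and the deactivated 1,1-disubstituted C7=C14 olefins react much more slowly) through the spiro transition state that gives the (10R) oxirane.

Compound list

1 | dimethyl (4R,5R)-2,2-dimethyl-1,3-dioxolane-4,5-dicarboxylate | COC(=O)[C@@H]1OC(C)(C)O[C@H]1C(=O)OC | starting material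
2 | N,O-dimethylhydroxylamine hydrochloride | CNOC.Cl | starting material
3 | (4R,5R)-N4,N5-dimethoxy-N4,N5,2,2-tetramethyl-1,3-dioxolane-4,5-dicarboxamide | CON(C)C(=O)[C@@H]1OC(C)(C)O[C@H]1C(=O)N(C)OC | intermediate
4 | methylmagnesium bromide | C[Mg]Br | starting material
5 | (4R,5R)-5-acetyl-N-methoxy-N,2,2-trimethyl-1,3-dioxolane-4-carboxamide | CC(=O)[C@@H]1OC(C)(C)O[C@H]1C(=O)N(C)OC | intermediate
6 | vinylmagnesium bromide | C=C[Mg]Br | starting material
7 | (4R,5R)-5-[(2R)-2-hydroxybut-3-en-2-yl]-N-methoxy-N,2,2-trimethyl-1,3-dioxolane-4-carboxamide | C=C[C@@](C)(O)[C@@H]1OC(C)(C)O[C@H]1C(=O)N(C)OC | intermediate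
8 | dimethyl (1-diazo-2-oxopropyl)phosphonate (Ohira–Bestmann reagent) | CC(=O)C(=[N+]=[N-])P(=O)(OC)OC | starting material
9 | (4R,5R)-5-[(2R)-2-hydroxybut-3-en-2-yl]-2,2-dimethyl-1,3-dioxolane-4-carbaldehyde | C=C[C@@](C)(O)[C@@H]1OC(C)(C)O[C@H]1C=O | intermediate
10 | (2R)-2-[(4R,5S)-5-ethynyl-2,2-dimethyl-1,3-dioxolan-4-yl]but-3-en-2-ol | C=C[C@@](C)(O)[C@@H]1OC(C)(C)O[C@H]1C#C | intermediate
11 | 4-methylpent-3-enoic acid | CC(C)=CCC(=O)O | starting material
12 | N-methoxy-N,4-dimethylpent-3-enamide | CON(C)C(=O)CC=C(C)C | intermediate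
13 | 1-[(4S,5R)-5-[(2R)-2-hydroxybut-3-en-2-yl]-2,2-dimethyl-1,3-dioxolan-4-yl]-6-methylhept-5-en-1-yn-3-one | C=C[C@@](C)(O)[C@@H]1OC(C)(C)O[C@H]1C#CC(=O)CC=C(C)C | intermediate
14 | (3S)-1-[(4S,5R)-5-[(2R)-2-hydroxybut-3-en-2-yl]-2,2-dimethyl-1,3-dioxolan-4-yl]-6-methylhept-5-en-1-yn-3-ol | C=C[C@@](C)(O)[C@@H]1OC(C)(C)O[C@H]1C#C[C@@H](O)CC=C(C)C | intermediate
15 | (trimethylsilyl)methylmagnesium chloride | C[Si](C)(C)C[Mg]Cl | starting material
16 | (1Z,3S)-1-[(4S,5R)-5-[(2R)-2-hydroxybut-3-en-2-yl]-2,2-dimethyl-1,3-dioxolan-4-yl]-6-methyl-2-[(trimethylsilyl)methyl]hepta-1,5-dien-3-ol | C=C[C@@](C)(O)[C@@H]1OC(C)(C)O[C@H]1/C=C(\C[Si](C)(C)C)[C@@H](O)CC=C(C)C | intermediate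
17 | angelic acid, (2Z)-2-methylbut-2-enoic acid | C/C=C(/C)C(=O)O | starting material
18 | (1Z,3S)-1-[(4S,5R)-5-[(2R)-2-hydroxybut-3-en-2-yl]-2,2-dimethyl-1,3-dioxolan-4-yl]-6-methyl-2-[(trimethylsilyl)methyl]hepta-1,5-dien-3-yl (2Z)-2-methylbut-2-enoate | C=C[C@@](C)(O)[C@@H]1OC(C)(C)O[C@H]1/C=C(\C[Si](C)(C)C)[C@@H](OC(=O)/C(C)=C\C)CC=C(C)C | intermediate
19 | (3S)-6-methyl-2-[(3aS,4S,7aS)-2,2,7-trimethyl-3a,4,5,7a-tetrahydro-1,3-benzodioxol-4-yl]hepta-1,5-dien-3-yl (2Z)-2-methylbut-2-enoate | C=C([C@H](CC=C(C)C)OC(=O)/C(C)=C\C)[C@@H]1CC=C(C)[C@@H]2OC(C)(C)O[C@@H]12 | intermediate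
20 | (3S)-2-[(1S,5S,6S)-5,6-dihydroxy-4-methylcyclohex-3-en-1-yl]-6-methylhepta-1,5-dien-3-yl (2Z)-2-methylbut-2-enoate | C=C([C@H](CC=C(C)C)OC(=O)/C(C)=C\C)[C@@H]1CC=C(C)[C@H](O)[C@H]1O | intermediate
21 | tert-butyl hydroperoxide | CC(C)(C)OO | starting material
22 | (3S)-2-[(1S,3S,4S,5R,6R)-4,5-dihydroxy-6-methyl-7-oxabicyclo[4.1.0]heptan-3-yl]-6-methylhepta-1,5-dien-3-yl (2Z)-2-methylbut-2-enoate | C=C([C@H](CC=C(C)C)OC(=O)/C(C)=C\C)[C@@H]1C[C@@H]2O[C@]2(C)[C@H](O)[C@H]1O | intermediate
23 | (3S)-6-methyl-2-[(1S,3S,4S,5R,6S)-6-methyl-4,5-bis{[(2Z)-2-methylbut-2-enoyl]oxy}-7-oxabicyclo[4.1.0]heptan-3-yl]hepta-1,5-dien-3-yl (2Z)-2-methylbut-2-enoate | C=C([C@H](CC=C(C)C)OC(=O)/C(C)=C\C)[C@@H]1C[C@@H]2O[C@]2(C)[C@H](OC(=O)/C(C)=C\C)[C@H]1OC(=O)/C(C)=C\C | intermediate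
24 | Oxone, active component potassium peroxymonosulfate KHSO5 | [K+].[O-]S(=O)(=O)OO | starting material
25 | (2S)-1-[(2R)-3,3-dimethyloxiran-2-yl]-3-[(1S,3S,4S,5R,6S)-6-methyl-4,5-bis{[(2Z)-2-methylbut-2-enoyl]oxy}-7-oxabicyclo[4.1.0]heptan-3-yl]but-3-en-2-yl (2Z)-2-methylbut-2-enoate | C=C([C@H](C[C@H]1OC1(C)C)OC(=O)/C(C)=C\C)[C@@H]1C[C@@H]2O[C@]2(C)[C@H](OC(=O)/C(C)=C\C)[C@H]1OC(=O)/C(C)=C\C | target

Total step count: 14. Longest linear sequence: 13 (steps 1–4 and 6–14 from 1; step 5 is the side branch).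

Steps most likely to fail

1. Step 10 (key ring closure). Ionisation beside the dioxolane may be diverted by a 1,2-hydride shift from C4 (oxocarbenium formation and loss of the acetal), by formation of the extended allyl cation that can only eliminate, or by protodesilylation before C–C bond formation. Fallback: the substrate is redesigned so that no acetal and no electron-rich oxygen flank the cation. Setting out from 18, the dioxolane would be removed (PPTS, MeOH, 40 °C) to give (3R,4R,5S,6Z,8S)-3,4,5-trihydroxy-3,11-dimethyl-7-[(trimethylsilyl)methyl]dodeca-1,6,10-trien-8-yl angelate F1. Its two secondary hydroxyls would be acylated with chloroacetic anhydride/pyridine at −20 °C (the tertiary carbinol stays free) to give the 4,5-bis(chloroacetate) F2. The electron-poor esters should suppress hydride migration from C4 and can assist ionisation as an acyloxonium, so the same catalytic Lewis-acid closure would now run on an acyclic, acetal-free substrate and give the cyclohexene 4,5-bis(chloroacetate) 8-angelate F3. Thiourea/NaHCO3 in EtOH would then remove both chloroacetates without touching the angelate, and the route is rejoined at diol 20.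

2. Step 8 (allylsilane installation). The silylmethyl group may transfer sluggishly from copper, addition may occur without hydroxyl direction, or the C6–magnesium intermediate may expel the C5 dioxolane oxygen to give an allene. Fallback: the C7–C14 bond is made by cross-coupling instead of carbometalation. Setting out from 14, hydroxyl-directed trans-hydrostannation (Bu3SnH, [Cp*RuCl]4 cat., CH2Cl2) should place tin on C7, proximal to the C8 hydroxyl, giving the (Z)-alkenylstannane F4. Iododestannylation (I2, CH2Cl2, 0 °C) would give the (Z)-alkenyl iodide F5 with retention. Kumada coupling with Me3SiCH2MgCl and Pd(PPh3)4 in THF would then return to allylsilane 16 with the same olefin geometry.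

3. Step 13 (bis-angeloylation of the epoxy diol). Acylation may stall at the hindered C4 hydroxyl next to the quaternary oxirane carbon, the angelate may isomerise to tiglate at 80 °C, or chloride may open the trisubstituted oxirane. Fallback: the (Z)-olefin of each angelate is built after acylation. Setting out from 22, both hydroxyls would be esterified with 2-[bis(2,2,2-trifluoroethoxy)phosphoryl]propanoic acid (DCC, DMAP, CH2Cl2) to give the bis(phosphonopropionate) F6. A double Still–Gennari olefination with acetaldehyde (KHMDS, 18-crown-6, THF, −78 °C) should then form both (Z)-2-methylbut-2-enoates and return to tris-angelate 23.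

Further compounds

F1 | step 10 | (3R,4R,5S,6Z,8S)-3,4,5-trihydroxy-3,11-dimethyl-7-[(trimethylsilyl)methyl]dodeca-1,6,10-trien-8-yl (2Z)-2-methylbut-2-enoate | C=C[C@@](C)(O)[C@H](O)[C@@H](O)/C=C(\C[Si](C)(C)C)[C@@H](OC(=O)/C(C)=C\C)CC=C(C)C
F2 | step 10 | (3R,4R,5S,6Z,8S)-4,5-bis[(chloroacetyl)oxy]-3-hydroxy-3,11-dimethyl-7-[(trimethylsilyl)methyl]dodeca-1,6,10-trien-8-yl (2Z)-2-methylbut-2-enoate | C=C[C@@](C)(O)[C@H](OC(=O)CCl)[C@@H](OC(=O)CCl)/C=C(\C[Si](C)(C)C)[C@@H](OC(=O)/C(C)=C\C)CC=C(C)C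
F3 | step 10 | (3S)-2-[(1S,5S,6S)-5,6-bis[(chloroacetyl)oxy]-4-methylcyclohex-3-en-1-yl]-6-methylhepta-1,5-dien-3-yl (2Z)-2-methylbut-2-enoate | C=C([C@H](CC=C(C)C)OC(=O)/C(C)=C\C)[C@@H]1CC=C(C)[C@H](OC(=O)CCl)[C@H]1OC(=O)CCl
F4 | step 8 | (1Z,3S)-1-[(4S,5R)-5-[(2R)-2-hydroxybut-3-en-2-yl]-2,2-dimethyl-1,3-dioxolan-4-yl]-6-methyl-2-(tributylstannyl)hepta-1,5-dien-3-ol | C=C[C@@](C)(O)[C@@H]1OC(C)(C)O[C@H]1/C=C(\[Sn](CCCC)(CCCC)CCCC)[C@@H](O)CC=C(C)C
F5 | step 8 | (1Z,3S)-1-[(4S,5R)-5-[(2R)-2-hydroxybut-3-en-2-yl]-2,2-dimethyl-1,3-dioxolan-4-yl]-2-iodo-6-methylhepta-1,5-dien-3-ol | C=C[C@@](C)(O)[C@@H]1OC(C)(C)O[C@H]1/C=C(\I)[C@@H](O)CC=C(C)C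
F6 | step 13 | 4,5-bis{2-[bis(2,2,2-trifluoroethoxy)phosphoryl]propanoate} of epoxy diol 22 (phosphonate α-carbons as epimer mixture) | C=C([C@H](CC=C(C)C)OC(=O)/C(C)=C\C)[C@@H]1C[C@@H]2O[C@]2(C)[C@H](OC(=O)C(C)P(=O)(OCC(F)(F)F)OCC(F)(F)F)[C@H]1OC(=O)C(C)P(=O)(OCC(F)(F)F)OCC(F)(F)F
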